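**Plan**

- Retrosynthesis: the C2–H and C3–H bonds of the flavanone are cut first, leading back to a flavone. Ring C is then cut at C4a–C4, C4–C3 and O1–C2 into 4-iodo-2-prenylresorcinol, carbon monoxide and 6-ethynyl-2,2-dimethylchroman.
- The key step is possible because ring C consists of a phenol oxygen of ring A (O1), a single carbonyl carbon (C4) and a two-carbon unit (C2–C3) carrying ring B. These correspond to an ortho-iodophenol, CO and an aryl alkyne.
- The iodophenol is cut at C–I and at the aryl–prenyl bond back to the bis(MOM) ether of resorcinol. The second of the two directed lithiations acts on a symmetric arene, so the iodine position is unambiguous. The alkyne is cut at the aryl–alkynyl bond and at the chroman ring back to 4-bromophenol, isoprene and ethynyltrimethylsilane.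
- Forward: ring A receives prenyl and iodine, the chroman ring is annulated onto ring B and the alkyne attached, ring C is closed by the palladium-catalysed three-component carbonylative annulation, and C2=C3 is reduced last.
- Stereochemistry: the only stereocentre, C2 (S), is set in the final step by a ligand-controlled copper hydride 1,4-reduction that leaves the prenyl alkene alone. No later step can erode it.

Key step: step 8

Assumption: (S)-DTBM-SEGPHOS on copper hydride is taken to deliver hydride to the C2 face that gives the (2S)-flavanone; if a model flavone shows the opposite sense, the (R)-ligand is used with no other change.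

**Route**

Step 1
Reactants: 1 resorcinol
Product: 2 1,3-bis(methoxymethoxy)benzene
Conditions: NaH, DMF, 0 °C; MOMCl, 0 °C → rt
Reagents that add atoms: chloromethyl methyl ether, COCCl
Why: Double Williamson-type O-alkylation of the resorcinol dianion gives the bis-acetal, whose oxygen atoms direct both later metalations.

Step 2
Reactants: 2 1,3-bis(methoxymethoxy)benzene; 3 prenyl bromide
Product: 5 1,3-bis(methoxymethoxy)-2-(3-methylbut-2-enyl)benzene, via C2 aryllithium 4 (not isolated)
Conditions: n-BuLi, THF, 0 °C → rt; CuI (10 mol%), then 3, −78 °C → rt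
Reagents that add atoms: none
Why: Directed ortho-metalation occurs at C2, the position flanked by both acetal oxygens, and copper-catalysed SN2 allylation of the aryllithium at the primary carbon of prenyl bromide installs the future C8 prenyl group.

Step 3
Reactants: 5 1,3-bis(methoxymethoxy)-2-(3-methylbut-2-enyl)benzene
Product: 7 1-iodo-2,4-bis(methoxymethoxy)-3-(3-methylbut-2-enyl)benzene, via C4 aryllithium 6 (not isolated)
Conditions: s-BuLi, TMEDA, THF, −78 °C; ICH2CH2I, −78 °C → rt
Reagents that add atoms: 1,2-diiodoethane, ICCI
Why: A second directed ortho-metalation, run cold so that ring deprotonation next to an acetal oxygen outruns removal of a benzylic–allylic proton, is followed by iodinolysis with an iodine source that is inert to the prenyl alkene; because 5 has a mirror plane through C2 and C5, the two open ortho sites are identical and only one iodide can form.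

Step 4
Reactants: 7 1-iodo-2,4-bis(methoxymethoxy)-3-(3-methylbut-2-enyl)benzene
Product: 8 4-iodo-2-(3-methylbut-2-enyl)benzene-1,3-diol
Conditions: 3 M HCl, MeOH, 40 °C
Reagents that add atoms: none
Why: Acid-catalysed transacetalisation to methanol removes both MOM groups under conditions expected to be too mild for hydroalkoxylation of the prenyl alkene or protodeiodination, and the two hydroxyls need not be differentiated because only the one next to iodine can later close ring C.

Step 5
Reactants: 9 4-bromophenol; 10 isoprene
Product: 12 6-bromo-2,2-dimethylchroman, via ortho-prenylphenol 11 (not isolated)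
Conditions: 85% H3PO4, heptane, 35 °C, sealed vessel
Reagents that add atoms: none
Why: Acid-catalysed Friedel–Crafts prenylation ortho to the hydroxyl (the para position is blocked by bromine) followed by Markovnikov hydroalkoxylation of the prenyl alkene closes the 2,2-dimethylchroman ring in a formal [3+3] annulation.

Step 6
Reactants: 12 6-bromo-2,2-dimethylchroman; 13 ethynyltrimethylsilane
Product: 14 trimethyl[(2,2-dimethylchroman-6-yl)ethynyl]silane
Conditions: PdCl2(PPh3)2 (3 mol%), CuI (5 mol%), Et3N, 70 °C, sealed tube
Reagents that add atoms: none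
Why: Sonogashira coupling of the aryl bromide with the silyl-capped alkyne, heated because the ring is electron-rich, gives the protected arylacetylene without double arylation.

Step 7
Reactants: 14 trimethyl[(2,2-dimethylchroman-6-yl)ethynyl]silane
Product: 15 6-ethynyl-2,2-dimethylchroman
Conditions: K2CO3, MeOH, rt
Reagents that add atoms: none
Why: Base-catalysed methanolysis of the alkynyl C–Si bond (protodesilylation) frees the terminal alkyne.

Step 8
Reactants: 8 4-iodo-2-(3-methylbut-2-enyl)benzene-1,3-diol; 16 carbon monoxide; 15 6-ethynyl-2,2-dimethylchroman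
Product: 19 7-hydroxy-2-(2,2-dimethylchroman-6-yl)-8-(3-methylbut-2-enyl)chromen-4-one, via ynone 17 (not isolated), via enaminone 18 (not isolated)
Conditions: PdCl2(PPh3)2 (5 mol%), CO (20 bar), Et2NH, 120 °C
Reagents that add atoms: none
Why: Oxidative addition of zerovalent palladium (formed in the flask from PdCl2(PPh3)2) into the aryl–iodine bond of 8 is followed by CO insertion to an aroyl complex of divalent palladium, and amine-assisted transfer of the alkynyl group of 15 with reductive elimination forms C4a–C4 and C4–C3 in ynone 17. Diethylamine then adds to C2 of the ynone to give enaminone 18, and the hydroxyl ortho to the ketone displaces the amine at C2, forming O1–C2 and closing ring C by a six-membered (6-endo) addition–elimination. The closest known reaction type is the carbonylative Sonogashira coupling of ortho-iodophenols with terminal alkynes with in situ annulation to flavones. No stereocentre is formed. The step needs carbonylative rather than direct alkynylation, which CO pressure and the absence of a copper co-catalyst should secure, and six- rather than five-membered closure, which the secondary amine secures because the enaminone can only be attacked at C2, whereas direct phenoxide attack on the ynone would lead to the aurone. Only the hydroxyl next to the former C–I carbon can reach C2, so the second hydroxyl remains as the free C7–OH and the prenyl group ends up at C8 as a spectator.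

Step 9
Reactants: 19 7-hydroxy-2-(2,2-dimethylchroman-6-yl)-8-(3-methylbut-2-enyl)chromen-4-one
Product: 22 euchrenone a17 [(2S)-7-hydroxy-2-(2,2-dimethylchroman-6-yl)-8-(3-methylbut-2-enyl)chroman-4-one], via silyl ether 20 (not isolated), via silyl enol ether 21 (not isolated)
Conditions: Cu(OAc)2·H2O (5 mol%), (S)-DTBM-SEGPHOS (5.5 mol%), (EtO)2MeSiH (4 equiv), THF/toluene, 0 °C → rt; then 1 M HCl, THF, 0 °C
Reagents that add atoms: none
Why: Copper hydride asymmetric conjugate reduction of a 2-substituted chromone: the phenol is first silylated with loss of H2, the bisphosphine-bound monovalent copper hydride delivers hydride to one face of C2 under control of the chiral ligand to set the (2S) centre, the enolate is held as silyl enol ether 21 so that neither the C4 carbonyl nor the unactivated trisubstituted prenyl alkene (which a dihydrogen-based hydrogenation catalyst would put at risk) is reduced, and mild acidic hydrolysis releases the flavanone without exposing C2 to base.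

**Compound list**

1 | resorcinol | Oc1cccc(O)c1 | starting material
2 | 1,3-bis(methoxymethoxy)benzene | COCOc1cccc(OCOC)c1 | intermediate
3 | prenyl bromide (1-bromo-3-methylbut-2-ene) | CC(C)=CCBr | starting material
4 | 2-lithio-1,3-bis(methoxymethoxy)benzene | [Li]c1c(OCOC)cccc1OCOC | intermediate
5 | 1,3-bis(methoxymethoxy)-2-(3-methylbut-2-enyl)benzene | CC(C)=CCc1c(OCOC)cccc1OCOC | intermediate
6 | 4-lithio-1,3-bis(methoxymethoxy)-2-(3-methylbut-2-enyl)benzene | CC(C)=CCc1c(OCOC)ccc([Li])c1OCOC | intermediate
7 | 1-iodo-2,4-bis(methoxymethoxy)-3-(3-methylbut-2-enyl)benzene | CC(C)=CCc1c(OCOC)ccc(I)c1OCOC | intermediate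
8 | 4-iodo-2-(3-methylbut-2-enyl)benzene-1,3-diol | CC(C)=CCc1c(O)ccc(I)c1O | intermediate
9 | 4-bromophenol | Oc1ccc(Br)cc1 | starting material
10 | isoprene | C=CC(C)=C | starting material
11 | 4-bromo-2-(3-methylbut-2-enyl)phenol | CC(C)=CCc1cc(Br)ccc1O | intermediate
12 | 6-bromo-2,2-dimethylchroman | CC1(C)CCc2cc(Br)ccc2O1 | intermediate
13 | ethynyltrimethylsilane | C#C[Si](C)(C)C | starting material
14 | trimethyl[(2,2-dimethylchroman-6-yl)ethynyl]silane | CC1(C)CCc2cc(C#C[Si](C)(C)C)ccc2O1 | intermediate
15 | 6-ethynyl-2,2-dimethylchroman | C#Cc1ccc2c(c1)CCC(C)(C)O2 | intermediate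
16 | carbon monoxide | [C-]#[O+] | starting material
17 | 1-[2,4-dihydroxy-3-(3-methylbut-2-enyl)phenyl]-3-(2,2-dimethylchroman-6-yl)prop-2-yn-1-one | CC(C)=CCc1c(O)ccc(C(=O)C#Cc2ccc3c(c2)CCC(C)(C)O3)c1O | intermediate
18 | 3-(diethylamino)-1-[2,4-dihydroxy-3-(3-methylbut-2-enyl)phenyl]-3-(2,2-dimethylchroman-6-yl)prop-2-en-1-one | CC(C)=CCc1c(O)ccc(C(=O)C=C(N(CC)CC)c2ccc3c(c2)CCC(C)(C)O3)c1O | intermediate
19 | 7-hydroxy-2-(2,2-dimethylchroman-6-yl)-8-(3-methylbut-2-enyl)chromen-4-one | CC(C)=CCc1c(O)ccc2c1OC(c1ccc3c(c1)CCC(C)(C)O3)=CC2=O | intermediate
20 | 7-[diethoxy(methyl)silyloxy]-2-(2,2-dimethylchroman-6-yl)-8-(3-methylbut-2-enyl)chromen-4-one | CCO[Si](C)(OCC)Oc1ccc2c(c1CC=C(C)C)OC(c1ccc3c(c1)CCC(C)(C)O3)=CC2=O | intermediate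
21 | (2S)-4,7-bis[diethoxy(methyl)silyloxy]-2-(2,2-dimethylchroman-6-yl)-8-(3-methylbut-2-enyl)-2H-chromene | CCO[Si](C)(OCC)Oc1ccc2c(c1CC=C(C)C)O[C@H](c1ccc3c(c1)CCC(C)(C)O3)C=C2O[Si](C)(OCC)OCC | intermediate
22 | euchrenone a17, (2S)-7-hydroxy-2-(2,2-dimethylchroman-6-yl)-8-(3-methylbut-2-enyl)chroman-4-one | CC(C)=CCc1c(O)ccc2c1O[C@H](c1ccc3c(c1)CCC(C)(C)O3)CC2=O | target

**Step count**

Total step count: 9.
Longest linear sequence: 6 steps (steps 1, 2, 3, 4, 8 and 9, from resorcinol).

**Steps most likely to fail**

Step 9. The copper hydride may discriminate poorly between the two faces of C2 in an electron-rich 2-arylchromone, hydride transfer may be slow, or the copper enolate may expel the ring oxygen and open ring C. The fallback sets out from flavone 19 and comes back at 22. A non-selective 1,4-reduction with an achiral copper hydride (Cu(OAc)2·H2O, 1,2-bis(diphenylphosphino)benzene, (EtO)2MeSiH, then dilute HCl) should give racemic 7-hydroxy-2-(2,2-dimethylchroman-6-yl)-8-(3-methylbut-2-enyl)chroman-4-one F1. Kinetic resolution by asymmetric transfer hydrogenation (Cp*RhCl[(R,R)-TsDPEN], HCO2H/Et3N, EtOAc, rt; the catalyst antipode is chosen to consume the 2R ketone) should then reduce the unwanted enantiomer to the cis alcohol (2R,4R)-2-(2,2-dimethylchroman-6-yl)-8-(3-methylbut-2-enyl)chromane-4,7-diol F2. The untouched (2S)-ketone 22 is separated by chromatography. Transfer hydrogenation does not reduce the prenyl alkene, and the same resolution can upgrade material of insufficient enantiomeric purity from step 9.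

Step 8. The aroylpalladium intermediate may be captured by diethylamine or by a phenoxide (amide or aryl ester formation), direct non-carbonylative alkynylation may lead on to a benzofuran, or oxidative addition into the doubly hydroxylated ring may be slow. The fallback sets out from arene 5 (with alkyne 15) and comes back at ynone 17 and thus at flavone 19, without palladium or CO. Lithiation of 5 as in step 3 and quenching with DMF should give 2,4-bis(methoxymethoxy)-3-(3-methylbut-2-enyl)benzaldehyde F3. Addition of the lithium acetylide of 15 (n-BuLi, THF, −78 °C) gives racemic 1-[2,4-bis(methoxymethoxy)-3-(3-methylbut-2-enyl)phenyl]-3-(2,2-dimethylchroman-6-yl)prop-2-yn-1-ol F4. Oxidation with MnO2 (CH2Cl2, rt) gives 1-[2,4-bis(methoxymethoxy)-3-(3-methylbut-2-enyl)phenyl]-3-(2,2-dimethylchroman-6-yl)prop-2-yn-1-one F5. Removal of both acetals (HCl, MeOH, rt) gives ynone 17, which diethylamine in ethanol closes to flavone 19 through the same enaminone as in the route.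

Step 3. The base may remove a proton from the benzylic–allylic methylene instead of the ring (lateral metalation), leading to side-chain iodination or migration of the alkene. The fallback sets out from 5 and comes back at diol 8, replacing metalation by electrophilic aromatic substitution. Acidic removal of both acetals (HCl, MeOH, 40 °C) gives 2-(3-methylbut-2-enyl)benzene-1,3-diol F6. Mono-iodination of its phenoxide (I2, 1.0 equiv, NaHCO3, THF/H2O, 0 °C) should then give 8. F6 is symmetric, so either open ortho site leads to 8. The highly activated phenoxide ring is expected to be iodinated faster than the alkene undergoes iodoetherification, provided the iodine is kept to one equivalent at low temperature.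

**Further compounds**

F1 | step 9 | racemic 7-hydroxy-2-(2,2-dimethylchroman-6-yl)-8-(3-methylbut-2-enyl)chroman-4-one | CC(C)=CCc1c(O)ccc2c1OC(c1ccc3c(c1)CCC(C)(C)O3)CC2=O
F2 | step 9 | (2R,4R)-2-(2,2-dimethylchroman-6-yl)-8-(3-methylbut-2-enyl)chromane-4,7-diol | CC(C)=CCc1c(O)ccc2c1O[C@@H](c1ccc3c(c1)CCC(C)(C)O3)C[C@H]2O
F3 | step 8 | 2,4-bis(methoxymethoxy)-3-(3-methylbut-2-enyl)benzaldehyde | CC(C)=CCc1c(OCOC)ccc(C=O)c1OCOC
F4 | step 8 | racemic 1-[2,4-bis(methoxymethoxy)-3-(3-methylbut-2-enyl)phenyl]-3-(2,2-dimethylchroman-6-yl)prop-2-yn-1-ol | CC(C)=CCc1c(OCOC)ccc(C(O)C#Cc2ccc3c(c2)CCC(C)(C)O3)c1OCOC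
F5 | step 8 | 1-[2,4-bis(methoxymethoxy)-3-(3-methylbut-2-enyl)phenyl]-3-(2,2-dimethylchroman-6-yl)prop-2-yn-1-one | CC(C)=CCc1c(OCOC)ccc(C(=O)C#Cc2ccc3c(c2)CCC(C)(C)O3)c1OCOC
F6 | step 3 | 2-(3-methylbut-2-enyl)benzene-1,3-diol | CC(C)=CCc1c(O)cccc1O
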